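**Plan**

1. Numbering: C1 (CH–OAc), C2 (CH2), C3 (quaternary, CH3), C4 (CH–OH), C5 (CH2), C6 (=C–CH3), C7 (=CH), C8 (CH–O-aroyl), C9 (ring-fusion CH), C10 (C(OH)–iPr); ring A = C1, C2, C3, C9, C10; ring B = C3 to C9 through C4–C8.
2. Retrosynthesis: take off the acetate and the 4-hydroxybenzoate, trace the C1/C10 cis-diol to a C1=C10 isopropyl alkene (from a C10 ketone), open ring B at C6=C7 (metathesis), cut C7–C8 (vinyl) and C4–C5 (methallyl), and last cut the ring-fusion bond C3–C9 of ring A.
3. Enabling feature: C9 sits between the oxygen-bearing C8 and C10, and C3 carries the oxygen-bearing C4, so both ends of C3–C9 are donor (enolate-type) carbons; the bond is made by one-electron oxidation, the C9 radical of a C8-amide/C10-ketone adding to C3 of a C3=C4 methyl enol ether, with C4 ending as the aldehyde.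
4. Forward order: chain C8–C9–C10–C1–C2–C3=C4, then ring A (step 4), then the C4–C5 and C7–C8 bonds, then ring B (C6=C7), then the C8 ester, then the ring A alkene, diol and acetate.
5. Stereochemistry: C3 from the trans-2,5-dimethylpyrrolidine amide in the radical closure; C9 by cis-lactonization onto the C4 hydroxyl (which also releases the auxiliary); C4 from the Ipc2B methallyl reagent; C8 by hydride addition to the convex face of the cis-fused enone; C1 and C10 by OsO4 on the convex face of ring A.

Key step: step 4

Remark on the auxiliary: the amide has to deliver the enol ether face that gives (S)-C3; the enantiomer of trans-2,5-dimethylpyrrolidine to be used in step 1 is assigned by a test cyclization, and nothing else depends on the choice, because the auxiliary leaves in step 6.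
Remark on the enol ether: the Wittig reaction of step 2 gives both geometries; C4 ends as the aldehyde carbon, so the mixture is carried to step 4 and the E isomer is drawn.

**Route**

Step 1
Reactants: 1 trans-2,5-dimethylpyrrolidine (the enantiomer that gives (S)-C3 in step 4)
Product: 2 1-(trans-2,5-dimethylpyrrolidin-1-yl)ethan-1-one (N-acetyl auxiliary)
Conditions: Ac2O, Et3N, CH2Cl2, 0 °C → rt
Reagents that add atoms: acetic anhydride, CC(=O)OC(C)=O
Why: Acylation of the secondary amine by the anhydride (N-acetylation) is fast and does not touch the two stereocenters of the C2-symmetric pyrrolidine.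

Step 2
Reactants: 3 methyl levulinate
Product: 4 methyl (E)-5-methoxy-4-methylpent-4-enoate
Conditions: Ph3P(CH2OMe)Cl, KOtBu, THF, 0 °C → rt
Reagents that add atoms: (methoxymethyl)triphenylphosphonium chloride, COC[P+](c1ccccc1)(c1ccccc1)c1ccccc1.[Cl-]
Why: Wittig olefination with the methoxymethylene ylide converts the ketone into the methyl enol ether while the less electrophilic methyl ester is left alone, so C4 enters at the enol ether oxidation level.

Step 3
Reactants: 2 1-(trans-2,5-dimethylpyrrolidin-1-yl)ethan-1-one; 4 methyl (E)-5-methoxy-4-methylpent-4-enoate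
Product: 5 (E)-1-(trans-2,5-dimethylpyrrolidin-1-yl)-7-methoxy-6-methylhept-6-ene-1,3-dione (C8 amide, C10 ketone, C3=C4 enol ether)
Conditions: LiN(iPr)2 (2.1 equiv), 2 (2.0 equiv), THF, −78 °C; then 4, −78 → 0 °C; aq. NH4Cl
Reagents that add atoms: none
Why: Crossed Claisen condensation, in which the lithium enolate of the tertiary acetamide is acylated on carbon by the methyl ester and deprotonation of the product by the second equivalent of enolate drives the reaction; the enol ether is inert to base and the excess of 2 is recovered.

Step 4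
Reactants: 5 (E)-1-(trans-2,5-dimethylpyrrolidin-1-yl)-7-methoxy-6-methylhept-6-ene-1,3-dione
Product: 7 [(1S,2S)-2-formyl-2-methyl-5-oxocyclopentyl](trans-2,5-dimethylpyrrolidin-1-yl)methanone (ring A; C10 ketone; C4 aldehyde on quaternary C3; C8 amide on C9), via acetoxy methoxy acetal 6 (not isolated)
Conditions: Mn(OAc)3·2H2O (2.2 equiv), Cu(OAc)2·H2O (0.2 equiv), KOAc, AcOH, 25 °C; then 1 M HCl, THF, 0 °C
Reagents that add atoms: water, O (aldehyde oxygen on hydrolysis of 6)
Why: Mn(OAc)3 converts the β-keto amide into its trivalent manganese enolate and oxidizes it to the electrophilic C9 radical, which adds to C3, the electron-rich β-carbon of the enol ether; the α-methoxy radical left at C4 is oxidized by Cu(OAc)2 (divalent copper, turned over by Mn(OAc)3) to the oxocarbenium ion, which acetate captures as acetal 6 and dilute acid hydrolyses to the aldehyde. The closest known reaction type is the Mn(OAc)3/Cu(OAc)2 oxidative free-radical cyclization of unsaturated β-keto esters and amides, 2,5-dimethylpyrrolidine amides included, with the oxidative radical addition of 1,3-dicarbonyl compounds to enol ethers as the model for the acceptor. Ring A closes by 5-exo-trig attack of C9 on C3. Quaternary C3 is set by the C2-symmetric amide, whose flanking methyl groups shield one face of the planar C9 radical so that the tether presents one enol ether face; C9 is epimerizable, is drawn with the amide cis to the formyl group (trans to the larger methyl), and is fixed in step 6. The step needs attack at the fully substituted C3 instead of 6-endo attack at C4, which the polarity match (electrophilic radical, nucleophilic β-carbon) and the oxygen stabilization of the C4 radical should secure. Over-oxidation of 7 is not expected, because the hindered tertiary β-keto amide enolizes slowly and the new aldehyde has no α-hydrogen.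

Step 5
Reactants: 7 [(1S,2S)-2-formyl-2-methyl-5-oxocyclopentyl](trans-2,5-dimethylpyrrolidin-1-yl)methanone
Product: 8 [(1S,2S)-2-[(1S)-1-hydroxy-3-methylbut-3-en-1-yl]-2-methyl-5-oxocyclopentyl](trans-2,5-dimethylpyrrolidin-1-yl)methanone (C4 carbinol with C5, C6 and the C6 methyl attached)
Conditions: (−)-Ipc2BOMe, methallylmagnesium chloride, Et2O, 0 °C → rt; then 7, −78 °C; HOCH2CH2NH2 work-up
Reagents that add atoms: methallylmagnesium chloride, CC(=C)C[Mg]Cl (transferred through boron)
Why: Brown methallylboration proceeds through a closed chair transition state and is selective for the aldehyde over the ketone and amide, and the isopinocampheyl groups of the reagent derived from (+)-α-pinene direct the methallyl group to the Si face of the C4 aldehyde, which sets (S)-C4 under reagent control.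

Step 6
Reactants: 8 [(1S,2S)-2-[(1S)-1-hydroxy-3-methylbut-3-en-1-yl]-2-methyl-5-oxocyclopentyl](trans-2,5-dimethylpyrrolidin-1-yl)methanone
Product: 9 (3S,3aS,6aS)-3a-methyl-3-(2-methylprop-2-en-1-yl)tetrahydro-1H-cyclopenta[c]furan-1,6(6aH)-dione (keto lactone: C8(=O)–O–C4 cis-fused to ring A, C10 ketone)
Conditions: TsOH·H2O (1.5 equiv), toluene, 70 °C; aq. NaHCO3 (amine recovered)
Reagents that add atoms: none
Why: Acid-promoted N→O acyl transfer of the γ-hydroxy amide (lactonization) gives the cis-fused γ-lactone and expels the protonated amine; only the C9 epimer with C8 cis to C4 can close and the other one equilibrates through the enol of the β-keto amide, so the step fixes C9 and returns the auxiliary.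

Step 7
Reactants: 9 keto lactone
Product: 10 C10 ethylene ketal of keto lactone 9 (dioxolane on C10; lactone, methallyl group and configuration unchanged)
Conditions: HOCH2CH2OH, TsOH·H2O (cat.), benzene, reflux (Dean–Stark)
Reagents that add atoms: ethylene glycol, OCCO
Why: Acid-catalysed dioxolane formation with azeotropic removal of water, as for acetoacetates, masks the C10 ketone so that C9–H is no longer that of a β-dicarbonyl compound in the hydride and Grignard steps, and the 1,1-disubstituted alkene tolerates these conditions.

Step 8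
Reactants: 10 ketal lactone
Product: 12 (1S)-1-[(6R,7S)-6-(1-hydroxyprop-2-en-1-yl)-7-methyl-1,4-dioxaspiro[4.4]nonan-7-yl]-3-methylbut-3-en-1-ol (C4 and C8 diol; both C8 epimers), via lactol 11 (not isolated)
Conditions: iBu2AlH, toluene, −78 °C; then CH2=CHMgBr (4 equiv), THF, −78 °C → rt; aq. potassium sodium tartrate
Reagents that add atoms: vinylmagnesium bromide, C=C[Mg]Br
Why: Half-reduction of the γ-lactone by iBu2AlH stops at the aluminium lactolate at −78 °C, and the vinyl Grignard reagent then adds to the ring-opened hydroxy aldehyde (lactol opening and Grignard addition) to give the diol; the C8 configuration formed here is irrelevant because C8 is oxidized in step 10.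

Step 9
Reactants: 12 diene diol
Product: 13 bicyclic diol: cis-fused ring A/ring B skeleton with C10 ethylene ketal, C3 methyl, (4S)-C4–OH, C6(CH3)=C7 and C8–OH (both C8 epimers)
Conditions: second-generation Grubbs catalyst (H2IMes)(PCy3)Cl2Ru=CHPh (5 mol %), CH2Cl2, 40 °C
Reagents that add atoms: none
Why: Ring-closing olefin metathesis between the vinyl group and the 1,1-disubstituted alkene, held cis on ring A, closes the seven-membered ring B with the trisubstituted C6=C7 bond and is driven by loss of ethene, the free hydroxyls being tolerated by the ruthenium carbene.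

Step 10
Reactants: 13 bicyclic diol
Product: 14 hydroxy enone: C8 ketone conjugated with C6=C7, C4–OH free, C10 ketal
Conditions: MnO2, CH2Cl2, rt
Reagents that add atoms: none
Why: MnO2 oxidizes allylic alcohols selectively, so both C8 epimers converge to the enone while the saturated C4 hydroxyl stays.

Step 11
Reactants: 14 hydroxy enone
Product: 15 enone with C4–OTBS (tert-butyldimethylsilyl ether), C10 ketal
Conditions: TBSOTf, 2,6-lutidine, CH2Cl2, −78 → 0 °C
Reagents that add atoms: tert-butyldimethylsilyl triflate, CC(C)(C)[Si](C)(C)OS(=O)(=O)C(F)(F)F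
Why: The silyl triflate with 2,6-lutidine silylates even the hindered neopentyl-type C4 hydroxyl at low temperature without converting the enone into a silyl dienol ether.

Step 12
Reactants: 15 silyloxy enone
Product: 16 allylic alcohol: (8S)-C8–OH anti to C9–H, C4–OTBS, C10 ketal
Conditions: NaBH4, CeCl3·7H2O, MeOH, −78 °C
Reagents that add atoms: none
Why: Luche reduction gives clean 1,2-reduction of the enone, and hydride should add to C8 from the convex face of the cis-fused bicycle (the face of C9–H, away from ring A and its dioxolane), which places the C8 hydroxyl anti to C9–H as in the target.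

Step 13
Reactants: 17 4-hydroxybenzoic acid
Product: 19 4-[(tert-butyldimethylsilyl)oxy]benzoic acid, via silyl ester 18 (not isolated)
Conditions: TBSCl (2.5 equiv), imidazole, DMF, rt; then AcOH/THF/H2O, rt
Reagents that add atoms: tert-butyldimethylsilyl chloride, CC(C)(C)[Si](C)(C)Cl
Why: Silylation of both the phenol and the acid followed by mild aqueous acid, which hydrolyses only the labile silyl ester, leaves the acid with its phenol protected so that it cannot acylate itself.

Step 14
Reactants: 16 allylic alcohol; 19 4-[(tert-butyldimethylsilyl)oxy]benzoic acid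
Product: 20 C8 4-(TBS-oxy)benzoate of 16 (C4–OTBS, C10 ketal)
Conditions: EDC·HCl, DMAP, CH2Cl2, rt
Reagents that add atoms: none
Why: Steglich esterification (carbodiimide, DMAP) acylates the secondary allylic C8 hydroxyl with retention of configuration, since the C–O bond of the alcohol is not broken.

Step 15
Reactants: 20 ketal ester
Product: 21 C10 ketone (C8 aroate, C4–OTBS, C6=C7)
Conditions: PPTS, acetone/H2O, 60 °C
Reagents that add atoms: water, O
Why: Mild acid-catalysed hydrolysis of the dioxolane frees the C10 ketone, and PPTS is weak enough to spare both silyl ethers and the allylic ester.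

Step 16
Reactants: 21 C10 ketone
Product: 22 C1=C10 enol triflate (C10–OTf)
Conditions: KN(SiMe3)2, THF, −78 °C; then PhNTf2, −78 °C
Reagents that add atoms: N-phenylbis(trifluoromethanesulfonimide), O=S(=O)(N(c1ccccc1)S(=O)(=O)C(F)(F)F)C(F)(F)F
Why: Kinetic deprotonation with KN(SiMe3)2 at −78 °C should take place at the unhindered C1 methylene and not at the C9 methine (flanked by quaternary C3 and C8), and O-sulfonylation of the enolate by PhNTf2 gives the enol triflate, the low temperature and the direction of enolization keeping the β-aroyloxy group from E1cB elimination.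

Step 17
Reactants: 22 enol triflate
Product: 23 C1=C10 alkene with isopropyl on C10
Conditions: iPrMgCl, Fe(acac)3 (5 mol %), THF/NMP, −30 °C
Reagents that add atoms: isopropylmagnesium chloride, CC(C)[Mg]Cl
Why: Fe(acac)3-catalysed cross-coupling of alkenyl triflates with alkyl Grignard reagents (Kumada-type) is fast at −30 °C, tolerates esters and silyl ethers and accepts secondary alkyl groups, so isopropyl replaces the triflate at C10.

Step 18
Reactants: 23 isopropyl alkene
Product: 24 C1,C10 cis-diol (both hydroxyls cis to C9–H; isopropyl on C10)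
Conditions: OsO4 (5 mol %), NMO, acetone/H2O, 0 °C → rt
Reagents that add atoms: osmium tetroxide, O=[Os](=O)(=O)=O; N-methylmorpholine N-oxide, C[N+]1([O-])CCOCC1; water, O
Why: Upjohn dihydroxylation adds both oxygens suprafacially to the electron-richer C1=C10 alkene (C6=C7 is deactivated by the allylic aroyloxy group and screened by the C4 silyl ether and the C8 ester), and OsO4 should approach the convex face of ring A, anti to C8 on the adjacent C9, which sets C1 and C10.

Step 19
Reactants: 24 diol
Product: 25 C1 acetate (C10–OH free, C4–OTBS, aryl–OTBS)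
Conditions: Ac2O, pyridine, DMAP (cat.), CH2Cl2, 0 °C
Reagents that add atoms: acetic anhydride, CC(=O)OC(C)=O
Why: Acetylation with Ac2O/DMAP at 0 °C takes the secondary C1 hydroxyl only, the tertiary C10 hydroxyl being too hindered to react.

Step 20
Reactants: 25 bis-silyl acetate
Product: 26 CNP0146780.2 (target)
Conditions: HF·pyridine, THF/pyridine, 0 °C → rt
Reagents that add atoms: none
Why: Fluoride from HF·pyridine cleaves the aryl and the alkyl silyl ether in one operation, while the acetate, the benzoate, the tertiary alcohol and the alkene are stable to this buffered acid.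

**Compound list**

1 | trans-2,5-dimethylpyrrolidine (one enantiomer; the structures do not show its hand, here or in its amides) | CC1CCC(C)N1 | starting material
2 | 1-(trans-2,5-dimethylpyrrolidin-1-yl)ethan-1-one | CC(=O)N1C(C)CCC1C | intermediate
3 | methyl levulinate (methyl 4-oxopentanoate) | CC(=O)CCC(=O)OC | starting material
4 | methyl (E)-5-methoxy-4-methylpent-4-enoate (Z isomer carried with it) | CO/C=C(\C)CCC(=O)OC | intermediate
5 | (E)-1-(trans-2,5-dimethylpyrrolidin-1-yl)-7-methoxy-6-methylhept-6-ene-1,3-dione | CO/C=C(\C)CCC(=O)CC(=O)N1C(C)CCC1C | intermediate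
6 | [(1S,2S)-2-[acetoxy(methoxy)methyl]-2-methyl-5-oxocyclopentyl](trans-2,5-dimethylpyrrolidin-1-yl)methanone (both acetal epimers) | COC(OC(C)=O)[C@@]1(C)CCC(=O)[C@H]1C(=O)N1C(C)CCC1C | intermediate (not isolated)
7 | [(1S,2S)-2-formyl-2-methyl-5-oxocyclopentyl](trans-2,5-dimethylpyrrolidin-1-yl)methanone | O=C[C@@]1(C)CCC(=O)[C@H]1C(=O)N1C(C)CCC1C | intermediate
8 | [(1S,2S)-2-[(1S)-1-hydroxy-3-methylbut-3-en-1-yl]-2-methyl-5-oxocyclopentyl](trans-2,5-dimethylpyrrolidin-1-yl)methanone | CC(=C)C[C@H](O)[C@@]1(C)CCC(=O)[C@H]1C(=O)N1C(C)CCC1C | intermediate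
9 | (3S,3aS,6aS)-3a-methyl-3-(2-methylprop-2-en-1-yl)tetrahydro-1H-cyclopenta[c]furan-1,6(6aH)-dione | CC(=C)C[C@@H]1OC(=O)[C@@H]2C(=O)CC[C@]12C | intermediate
10 | C10 ethylene ketal of 9 | CC(=C)C[C@@H]1OC(=O)[C@@H]2C3(OCCO3)CC[C@]12C | intermediate
11 | lactol of 10 (C8–OH, both anomers) | CC(=C)C[C@@H]1OC(O)[C@@H]2C3(OCCO3)CC[C@]12C | intermediate (not isolated)
12 | (1S)-1-[(6R,7S)-6-(1-hydroxyprop-2-en-1-yl)-7-methyl-1,4-dioxaspiro[4.4]nonan-7-yl]-3-methylbut-3-en-1-ol (both C8 epimers) | CC(=C)C[C@H](O)[C@@]1(C)CCC2(OCCO2)[C@H]1C(O)C=C | intermediate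
13 | bicyclic diol: C10 ketal, (4S)-C4–OH, C6=C7, C8–OH (both C8 epimers) | C1C[C@]2(C)[C@@H](O)CC(C)=CC(O)[C@@H]2C13OCCO3 | intermediate
14 | hydroxy enone: C8 ketone, C4–OH, C10 ketal | C1C[C@]2(C)[C@@H](O)CC(C)=CC(=O)[C@@H]2C13OCCO3 | intermediate
15 | enone with C4–OTBS, C10 ketal | C1C[C@]2(C)[C@@H](O[Si](C)(C)C(C)(C)C)CC(C)=CC(=O)[C@@H]2C13OCCO3 | intermediate
16 | allylic alcohol: (8S)-C8–OH, C4–OTBS, C10 ketal | C1C[C@]2(C)[C@@H](O[Si](C)(C)C(C)(C)C)CC(C)=C[C@H](O)[C@@H]2C13OCCO3 | intermediate
17 | 4-hydroxybenzoic acid | OC(=O)c1ccc(O)cc1 | starting material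
18 | tert-butyldimethylsilyl 4-[(tert-butyldimethylsilyl)oxy]benzoate | CC(C)(C)[Si](C)(C)OC(=O)c1ccc(O[Si](C)(C)C(C)(C)C)cc1 | intermediate (not isolated)
19 | 4-[(tert-butyldimethylsilyl)oxy]benzoic acid | OC(=O)c1ccc(O[Si](C)(C)C(C)(C)C)cc1 | intermediate
20 | C8 4-(TBS-oxy)benzoate, C4–OTBS, C10 ketal | C1C[C@]2(C)[C@@H](O[Si](C)(C)C(C)(C)C)CC(C)=C[C@H](OC(=O)c3ccc(O[Si](C)(C)C(C)(C)C)cc3)[C@@H]2C14OCCO4 | intermediate
21 | C10 ketone, C8 aroate, C4–OTBS | C1C[C@]2(C)[C@@H](O[Si](C)(C)C(C)(C)C)CC(C)=C[C@H](OC(=O)c3ccc(O[Si](C)(C)C(C)(C)C)cc3)[C@@H]2C1=O | intermediate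
22 | C1=C10 enol triflate | FC(F)(F)S(=O)(=O)OC1=CC[C@]2(C)[C@@H](O[Si](C)(C)C(C)(C)C)CC(C)=C[C@H](OC(=O)c3ccc(O[Si](C)(C)C(C)(C)C)cc3)[C@@H]21 | intermediate
23 | C10-isopropyl C1=C10 alkene | CC(C)C1=CC[C@]2(C)[C@@H](O[Si](C)(C)C(C)(C)C)CC(C)=C[C@H](OC(=O)c3ccc(O[Si](C)(C)C(C)(C)C)cc3)[C@@H]21 | intermediate
24 | C1,C10 cis-diol | O[C@H]1C[C@]2(C)[C@@H](O[Si](C)(C)C(C)(C)C)CC(C)=C[C@H](OC(=O)c3ccc(O[Si](C)(C)C(C)(C)C)cc3)[C@@H]2[C@]1(O)C(C)C | intermediate
25 | C1 acetate, bis-silyl ether | CC(=O)O[C@H]1C[C@]2(C)[C@@H](O[Si](C)(C)C(C)(C)C)CC(C)=C[C@H](OC(=O)c3ccc(O[Si](C)(C)C(C)(C)C)cc3)[C@@H]2[C@]1(O)C(C)C | intermediate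
26 | CNP0146780.2: C1 acetate, C4–OH, C8 4-hydroxybenzoate, C10–OH (1S,3S,4S,8S,9R,10R in the route numbering) | CC(=O)O[C@H]1C[C@]2(C)[C@@H](O)CC(C)=C[C@H](OC(=O)c3ccc(O)cc3)[C@@H]2[C@]1(O)C(C)C | target

**Step count and risks**

Total step count: 20. Longest linear sequence: 18 steps (steps 1, 3–12 and 14–20, from 1).

Steps most likely to fail:

1. Step 4. The radical may close in the 6-endo sense at C4, the enol ether may be consumed by acid before it is attacked, or the amide may discriminate the two enol ether faces poorly. The fallback sets out from 5, made with whichever enantiomer of the auxiliary delivers (S)-C3 by this path, and returns at 7. Regitz diazo transfer to 5 (4-acetamidobenzenesulfonyl azide, Et3N, MeCN) should give the α-diazo β-keto amide F1. Rh2(OAc)4 in CH2Cl2 then brings about intramolecular cyclopropanation of the enol ether, which can only give the bicyclo[3.1.0]hexanone, the methoxycyclopropane F2, with the C3–C9 bond and ring A in place; a chiral dirhodium carboxylate can reinforce the auxiliary. Dilute HCl in wet THF opens this donor–acceptor cyclopropane at the C9–C4 bond and delivers 7.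

2. Step 12. Hydride may be delivered from the concave face, so that the C8 epimer or a mixture results. The fallback sets out from 15 and returns at 20. The epimeric product of the reduction, the 8-epi allylic alcohol F3, is esterified with acid 19 under Mitsunobu conditions (PPh3, DIAD, toluene, 0 °C), which forms the C8–O bond with inversion and gives 20 directly, in place of steps 12 and 14.

3. Step 16. Enolization toward C9 may be followed by E1cB loss of the aroate, or the enolate may form with the wrong regiochemistry. The fallback sets out from 21 and returns at 23. The weakly basic organocerium reagent from iPrMgCl and CeCl3 (THF, −78 °C) should add to the C10 ketone from the convex face and give the tertiary alcohol F4, with its hydroxyl on the concave face. Syn dehydration with the Burgess reagent (benzene, 50 °C) can use a C1 hydrogen but not C9–H, which is anti to the hydroxyl, and gives 23 without an enolate.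

**Further compounds**

F1 | step 4 | (E)-2-diazo-1-(trans-2,5-dimethylpyrrolidin-1-yl)-7-methoxy-6-methylhept-6-ene-1,3-dione | CO/C=C(\C)CCC(=O)C(=[N+]=[N-])C(=O)N1C(C)CCC1C
F2 | step 4 | (6-methoxy-5-methyl-2-oxobicyclo[3.1.0]hexan-1-yl)(trans-2,5-dimethylpyrrolidin-1-yl)methanone (methoxy cis to the C3 methyl) | CO[C@@H]1[C@@]2(C)CCC(=O)[C@@]12C(=O)N1C(C)CCC1C
F3 | step 12 | C8 epimer of allylic alcohol 16 | C1C[C@]2(C)[C@@H](O[Si](C)(C)C(C)(C)C)CC(C)=C[C@@H](O)[C@@H]2C13OCCO3
F4 | step 16 | C10 tertiary alcohol from 21 (isopropyl on the convex face, hydroxyl on the concave face) | C1C[C@]2(C)[C@@H](O[Si](C)(C)C(C)(C)C)CC(C)=C[C@H](OC(=O)c3ccc(O[Si](C)(C)C(C)(C)C)cc3)[C@@H]2[C@@]1(O)C(C)C
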